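The route rests on cutting the C2–C1' bond between ring C and the 4-hydroxyphenyl ring B. C2 is the β-carbon of the vinylogous ester O1–C2=C3–C4=O, so a flat, achiral 6,8-diprenyl-7-silyloxychromone can take up the aryl group of a boronic acid under rhodium/chiral-diene catalysis. That one operation attaches ring B, turns the pyranone into the chromanone and sets C2. The precursor carries both prenyl chains, installed by twofold cross-coupling of a 6,8-diiodochromone, and no free phenol. The enolizable C3 next to the new stereocenter is then oxygenated through its enol silane, anti to the aryl group, and fluoride unmasks both phenols.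

Key step: step 5

Assumption: the (S,S) antipode of the diene is taken as the one that delivers the aryl group to the Re face of C2 (the face that leads to 2S), by analogy with the usual facial model for cyclic enones; if a first run shows the opposite sense, the (R,R) antipode is used with no other change.

Step 1
Reactants: 1 2,4-dihydroxyacetophenone
Product: 2 2,4-dihydroxy-3,5-diiodoacetophenone
Conditions: I2 (0.85 eq), HIO3 (0.42 eq), EtOH/H2O, 35–40 °C
Reagents that add atoms: iodine, II; iodic acid, OI(=O)=O
Why: Electrophilic aromatic iodination in which iodic acid oxidizes iodine to an iodonium equivalent, which attacks C3 and C5 (both ortho to the 4-hydroxyl and activated by two oxygen donors), while C6, meta to both hydroxyls, stays free.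

Step 2
Reactants: 2 2,4-dihydroxy-3,5-diiodoacetophenone
Product: 4 7-hydroxy-6,8-diiodochromen-4-one, via enaminone 3 (not isolated)
Conditions: t-BuOCH(NMe2)2 (3.5 eq), PhMe, 90 °C; volatiles removed; then conc. HCl, MeOH, 50 °C
Reagents that add atoms: tert-butoxybis(dimethylamino)methane, CN(C)C(OC(C)(C)C)N(C)C
Why: Enaminone route to chromones, in which aminomethylenation of the methyl ketone is followed by acid-promoted conjugate addition of the 2-hydroxyl and loss of dimethylamine; the tert-butoxy aminal is used because, unlike a formamide dimethyl acetal, it cannot O-methylate the acidic diiodophenol.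

Step 3
Reactants: 4 7-hydroxy-6,8-diiodochromen-4-one
Product: 5 7-(tert-butyldimethylsilyloxy)-6,8-diiodochromen-4-one
Conditions: TBSCl (1.3 eq), imidazole (2.5 eq), DMF, rt
Reagents that add atoms: tert-butyldimethylsilyl chloride, CC(C)(C)[Si](C)(C)Cl
Why: Standard imidazole-mediated silylation of a phenol, which masks the only acidic proton before the palladium and rhodium steps; the two ortho substituents (iodine now, prenyl later) shield the Si–O bond of this vinylogous silyl ester from nucleophiles.

Step 4
Reactants: 5 7-(tert-butyldimethylsilyloxy)-6,8-diiodochromen-4-one; 6 tributyl(3-methylbut-2-enyl)stannane (2.6 eq)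
Product: 7 7-(tert-butyldimethylsilyloxy)-6,8-bis(3-methylbut-2-enyl)chromen-4-one
Conditions: Pd(PPh3)4 (10 mol%), degassed DMF, 90 °C
Reagents that add atoms: none
Why: Twofold Stille coupling of aryl iodides with an allylstannane, in which each C–I bond adds oxidatively to zerovalent palladium, the allyl unit is transferred from tin and reductive elimination at the unhindered CH2 terminus should give the linear prenyl arene under neutral, fluoride-free conditions that spare the silyl ether and the pyranone.

Step 5
Reactants: 7 7-(tert-butyldimethylsilyloxy)-6,8-bis(3-methylbut-2-enyl)chromen-4-one; 8 4-(tert-butyldimethylsilyloxy)phenylboronic acid (2.5 eq)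
Product: 9 (2S)-7-(tert-butyldimethylsilyloxy)-2-[4-(tert-butyldimethylsilyloxy)phenyl]-6,8-bis(3-methylbut-2-enyl)chroman-4-one
Conditions: [RhCl(C2H4)2]2 (2.5 mol%), (1S,4S)-2,5-diphenylbicyclo[2.2.2]octa-2,5-diene (5.5 mol%), KOH (10 mol%), dioxane/H2O 10:1, 40 °C
Reagents that add atoms: none
Why: In this Hayashi–Miyaura-type asymmetric 1,4-addition the aryl group passes from boron to the hydroxo complex of monovalent rhodium, the aryl–rhodium species binds the polarized C2=C3 bond and inserts it so that the aryl carbon bonds to C2, and water protonates the resulting rhodium enolate at C3, releasing the flavanone and restoring Rh–OH. The closest known reaction type is the rhodium/chiral-diene-catalysed conjugate arylation of 2-unsubstituted chromones to flavanones. No ring closes: only the C2–C1' bond forms and the existing pyranone becomes a chromanone. The single new stereocenter, C2, is controlled by the twofold-symmetric chiral diene on rhodium, whose antipode is chosen for Re-face delivery to give 2S. The step needs enantioface selectivity on an achiral enone, which comes from the ligand alone, and site selectivity for C2=C3 over the prenyl olefins, which comes from conjugation to the C4 carbonyl because isolated trisubstituted olefins do not insert. The absence of free phenols and the buffering of the catalytic hydroxide by excess boronic acid should keep both silyl ethers in place and suppress retro-oxa-Michael racemization of the product.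

Step 6
Reactants: 9 (2S)-7-(tert-butyldimethylsilyloxy)-2-[4-(tert-butyldimethylsilyloxy)phenyl]-6,8-bis(3-methylbut-2-enyl)chroman-4-one
Product: 10 (2S)-7-(tert-butyldimethylsilyloxy)-2-[4-(tert-butyldimethylsilyloxy)phenyl]-6,8-bis(3-methylbut-2-enyl)-4-(trimethylsilyloxy)-2H-chromene
Conditions: TMSOTf (1.5 eq), Et3N (3 eq), CH2Cl2, 0 °C; non-aqueous work-up, used crude
Reagents that add atoms: trimethylsilyl triflate, C[Si](C)(C)OS(=O)(=O)C(F)(F)F
Why: Soft enolization, in which O-silylation of the C4 carbonyl and deprotonation at C3 (the only enolizable position) by the amine give the enol silane without a free enolate, so ring opening to the chalcone and loss of the C2 configuration are not expected.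

Step 7
Reactants: 10 (2S)-7-(tert-butyldimethylsilyloxy)-2-[4-(tert-butyldimethylsilyloxy)phenyl]-6,8-bis(3-methylbut-2-enyl)-4-(trimethylsilyloxy)-2H-chromene
Product: 13 (2R,3R)-3-hydroxy-7-(tert-butyldimethylsilyloxy)-2-[4-(tert-butyldimethylsilyloxy)phenyl]-6,8-bis(3-methylbut-2-enyl)chroman-4-one, via silyloxy epoxide 11 (not isolated), via 3-O-trimethylsilyl ketone 12 (not isolated)
Conditions: 2-(phenylsulfonyl)-3-phenyloxaziridine (1.3 eq), CH2Cl2, 0 °C to rt; then 10% aq. citric acid, THF, rt
Reagents that add atoms: 2-(phenylsulfonyl)-3-phenyloxaziridine, O=S(=O)(N1OC1c1ccccc1)c1ccccc1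
Why: Rubottom-type oxidation of an enol silane with a Davis N-sulfonyloxaziridine, in which oxygen is delivered to the face opposite the C2 aryl group (substrate control, giving the 2,3-trans 3R centre, also the thermodynamically preferred one), the siloxy epoxide opens with silyl migration and mild acid frees the 3-hydroxyl, while the unactivated prenyl olefins are not oxidized by this reagent at these temperatures (C2 is untouched; its descriptor changes from S to R only because C3 now outranks the aryl carbon).

Step 8
Reactants: 13 (2R,3R)-3-hydroxy-7-(tert-butyldimethylsilyloxy)-2-[4-(tert-butyldimethylsilyloxy)phenyl]-6,8-bis(3-methylbut-2-enyl)chroman-4-one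
Product: 14 Lespeflorin B2, (2R,3R)-3,7-dihydroxy-2-(4-hydroxyphenyl)-6,8-bis(3-methylbut-2-enyl)chroman-4-one
Conditions: TBAF (2.5 eq), AcOH (3 eq), THF, 0 °C
Reagents that add atoms: none
Why: Fluoride-mediated cleavage of both aryl silyl ethers, with acetic acid keeping the liberated phenols protonated, which should prevent ring opening through a phenoxide, epimerization at C2 or C3 and aerial oxidation to the flavonol.

Compound list
1 | 2,4-dihydroxyacetophenone | CC(=O)c1ccc(O)cc1O | starting material
2 | 2,4-dihydroxy-3,5-diiodoacetophenone | CC(=O)c1cc(I)c(O)c(I)c1O | intermediate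
3 | (E)-1-(2,4-dihydroxy-3,5-diiodophenyl)-3-(dimethylamino)prop-2-en-1-one (enaminone) | CN(C)/C=C/C(=O)c1cc(I)c(O)c(I)c1O | intermediate (not isolated)
4 | 7-hydroxy-6,8-diiodochromen-4-one | O=c1ccoc2c(I)c(O)c(I)cc12 | intermediate
5 | 7-(tert-butyldimethylsilyloxy)-6,8-diiodochromen-4-one | O=c1ccoc2c(I)c(O[Si](C)(C)C(C)(C)C)c(I)cc12 | intermediate
6 | tributyl(3-methylbut-2-enyl)stannane | CC(C)=CC[Sn](CCCC)(CCCC)CCCC | starting material
7 | 7-(tert-butyldimethylsilyloxy)-6,8-bis(3-methylbut-2-enyl)chromen-4-one | CC(C)=CCc1cc2c(=O)ccoc2c(CC=C(C)C)c1O[Si](C)(C)C(C)(C)C | intermediate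
8 | 4-(tert-butyldimethylsilyloxy)phenylboronic acid | CC(C)(C)[Si](C)(C)Oc1ccc(B(O)O)cc1 | starting material
9 | (2S)-7-(tert-butyldimethylsilyloxy)-2-[4-(tert-butyldimethylsilyloxy)phenyl]-6,8-bis(3-methylbut-2-enyl)chroman-4-one | CC(C)=CCc1cc2c(c(CC=C(C)C)c1O[Si](C)(C)C(C)(C)C)O[C@H](c1ccc(O[Si](C)(C)C(C)(C)C)cc1)CC2=O | intermediate
10 | (2S)-7-(tert-butyldimethylsilyloxy)-2-[4-(tert-butyldimethylsilyloxy)phenyl]-6,8-bis(3-methylbut-2-enyl)-4-(trimethylsilyloxy)-2H-chromene | CC(C)=CCc1cc2c(c(CC=C(C)C)c1O[Si](C)(C)C(C)(C)C)O[C@H](c1ccc(O[Si](C)(C)C(C)(C)C)cc1)C=C2O[Si](C)(C)C | intermediate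
11 | 3,4-epoxide of 10 carrying the trimethylsilyloxy group on C4, epoxide oxygen anti to the C2 aryl group (silyloxy epoxide) | CC(C)=CCc1cc2c(c(CC=C(C)C)c1O[Si](C)(C)C(C)(C)C)O[C@H](c1ccc(O[Si](C)(C)C(C)(C)C)cc1)[C@@H](O3)[C@]23O[Si](C)(C)C | intermediate (not isolated)
12 | (2R,3R)-7-(tert-butyldimethylsilyloxy)-2-[4-(tert-butyldimethylsilyloxy)phenyl]-6,8-bis(3-methylbut-2-enyl)-3-(trimethylsilyloxy)chroman-4-one | CC(C)=CCc1cc2c(c(CC=C(C)C)c1O[Si](C)(C)C(C)(C)C)O[C@H](c1ccc(O[Si](C)(C)C(C)(C)C)cc1)[C@@H](O[Si](C)(C)C)C2=O | intermediate (not isolated)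
13 | (2R,3R)-3-hydroxy-7-(tert-butyldimethylsilyloxy)-2-[4-(tert-butyldimethylsilyloxy)phenyl]-6,8-bis(3-methylbut-2-enyl)chroman-4-one | CC(C)=CCc1cc2c(c(CC=C(C)C)c1O[Si](C)(C)C(C)(C)C)O[C@H](c1ccc(O[Si](C)(C)C(C)(C)C)cc1)[C@@H](O)C2=O | intermediate
14 | Lespeflorin B2, (2R,3R)-3,7-dihydroxy-2-(4-hydroxyphenyl)-6,8-bis(3-methylbut-2-enyl)chroman-4-one | CC(C)=CCc1cc2c(c(CC=C(C)C)c1O)O[C@H](c1ccc(O)cc1)[C@@H](O)C2=O | target

Total step count: 8
Longest linear sequence: 8 steps (1 to 14); compounds 6 and 8 are bought.

Steps most likely to fail

Step 4. The twofold prenyl transfer may deliver the allyl unit through its substituted terminus (reverse prenyl), move the double bond into conjugation with ring A, or stall after the first coupling at the doubly flanked C8 position. Fallback: from compound 5, Stille coupling with allyltributylstannane (Pd(PPh3)4, DMF, 90 °C), where both allyl termini are identical, should give 7-(tert-butyldimethylsilyloxy)-6,8-di(prop-2-enyl)chromen-4-one F1. Twofold olefin cross-metathesis of F1 with excess 2-methylbut-2-ene (second-generation Grubbs catalyst, RuCl2(=CHPh)(PCy3)(H2IMes), CH2Cl2, 40 °C) then turns each allyl group into a prenyl group and returns to compound 7. The electron-poor C2=C3 bond of the pyranone is not expected to take part in the metathesis.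

Step 5. Insertion into the electron-rich chromone with a substituent at C8 may be slow, so that protodeboronation of 8 consumes the aryl donor. The enantiomeric purity may also erode through reversible ring opening of the flavanone, or the hindered aryl silyl ether may be lost in the aqueous medium. Fallback: from compounds 7 and 8, the same bond is made in a different catalytic manifold, with cationic divalent palladium carrying a chiral pyridine–oxazoline ligand (Pd(OCOCF3)2, the antipode of t-BuPyOx that gives Re-face delivery, NH4PF6, H2O, ClCH2CH2Cl, 60 °C). This system works through an aryl–palladium species formed by direct transmetalation, needs no base and tolerates air. It returns directly to compound 9 and makes no compound outside the main list (none, F0).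

Step 7. Oxygen transfer from the oxaziridine to the enol silane may be sluggish, so that hydrolysis back to 9 competes. Forcing the reaction may start oxidation of the prenyl olefins, and the facial selectivity at C3 may be incomplete. Fallback: from compound 10, a Lewis-acid-promoted O-selective nitroso aldol reaction with nitrosobenzene (TESOTf cat., CH2Cl2, −78 °C) forms the C3–O bond by attack of the enol silane on the N=O oxygen, anti to the aryl group, with no oxidant that can touch an olefin. This gives (2R,3R)-3-(N-phenylaminooxy)-7-(tert-butyldimethylsilyloxy)-2-[4-(tert-butyldimethylsilyloxy)phenyl]-6,8-bis(3-methylbut-2-enyl)chroman-4-one F2. Cleavage of the N–O bond of F2 (CuSO4 cat., MeOH, 0 °C) then returns to compound 13.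

Further compounds
F1 | step 4 | 7-(tert-butyldimethylsilyloxy)-6,8-di(prop-2-enyl)chromen-4-one | C=CCc1cc2c(=O)ccoc2c(CC=C)c1O[Si](C)(C)C(C)(C)C
F0 | step 5 | none | none
F2 | step 7 | (2R,3R)-3-(N-phenylaminooxy)-7-(tert-butyldimethylsilyloxy)-2-[4-(tert-butyldimethylsilyloxy)phenyl]-6,8-bis(3-methylbut-2-enyl)chroman-4-one | CC(C)=CCc1cc2c(c(CC=C(C)C)c1O[Si](C)(C)C(C)(C)C)O[C@H](c1ccc(O[Si](C)(C)C(C)(C)C)cc1)[C@@H](ONc1ccccc1)C2=O
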